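## Structural features

The target is a C20 bromoditerpenoid acetate. A monocyclic ring A (C1–C6) is joined through one methylene (C7) to C8 of a trans-fused hydrindane (ring B: C8–C11 and C16; ring C: C11–C16), whose angular carbon C11 carries the hydroxymethyl carbon C17. Ring A holds two stereocentres in a 1,4-cis relationship (tertiary C1–OAc axial, secondary C4–Br equatorial) with the gem-dimethyl carbon C5 between them. The bicycle holds five more: C8, C16, C11 and C12 are contiguous, and the tertiary carbinol C15 (hydroxyl axial, syn to C17) stands next to C16. Both bromides are secondary and neopentyl-like (C4 beside C5, C12 beside quaternary C11), so neither can be made reliably by substitution on an alcohol; each has to come from addition to an olefin or from an sp2 carbon. The fragile points are the tertiary carbinols and the tertiary acetate (ionisation under acid; the 1,3-diaxial pair C15–OH/C17–OH can close to a bridged ether), the bromides (strong base, halogen–metal exchange, nucleophilic hydride when heated) and the need to acetylate one tertiary hydroxyl beside another and a primary one. The real difficulty is twofold: the quaternary C11 of a trans-hydrindane flanked by the C12 bromide, and the transfer of configuration to ring A, which is insulated from the bicycle by C7. The key step uses the ring A pattern C4(Br)–C5(Me2)–C6–C1(O): a bromonium ion on a C4=C5 isopropylidene unit is opened by the methylene carbon C6 of a C1=C6 1,1-disubstituted olefin, and the C1 cation is taken by water.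

## Logic of the disconnections

34 ⇒ 31 (through 33). The acetyl C–O bond on C1 is cut. The ester is put on last because a tertiary acetate would not survive the hydride steps that shape the bicycle. The demand is differentiation of three hydroxyls: C17–OH is acetylated together with C1–OH and released again by mild methanolysis, while the much more hindered C15–OH must stay untouched.

31 ⇒ 30. C5–C6, C4–Br and C1–O are cut together, which opens ring A to a 1,5-diene chain and removes one ring, two stereocentres and both heteroatoms of ring A. The forward step must select one face of the remote C4=C5 olefin, close through a chair and deliver water axially to C1. 30 is kept as the free diol: C15–OH lies on the face opposite to the C7 chain and cannot reach C1, and the free hydroxyls keep the substrate compatible with an aqueous enzyme medium.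

30 ⇒ 29 ⇒ 28 ⇒ 27. The C15–O bond is traced to an epoxide, the epoxide to the C14=C15 olefin, and C17–OH to an aldehyde. The olefin is the retron of a cycloaddition, and the axial C17–OH is placed to deliver oxygen to the β face. The forward steps must epoxidise only the ring olefin (two side-chain olefins are present) and open the epoxide with hydride at C14.

27 ⇒ 26. C11–C16 and C12–C13 are cut; rings B and C and the stereocentres C11, C12 and C16 fall back on the single stereocentre C8. The demands are a Z bromo enal (bromine cis to the formyl carbon C17), an endo formyl group (trans fusion), and allylic strain between the C15 methyl and the C8 substituents to fix the diene face.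

26 ⇒ 25 ⇒ 24 ⇒ 23 ⇒ 21 + 22. C13=C14 and C15=C16 are cut as two Wittig olefinations, and C17 is taken back to a silyl-protected alcohol. The dienophile carbonyl is unmasked only at the end, because a β-bromo enal would not survive ylides or hydrides. The demands are E geometry at C15=C16 and no epimerisation at C8.

21 ⇒ 20 ⇒ 19 ⇒ 12 + 17. The C7–C8 bond is cut. The complete C1–C7 chain of ring A enters as an allylic bromide in the auxiliary-controlled alkylation that creates C8. This removes any need to generate a C7 organometallic later beside the C12 bromide, and it shortens the route. The price is that two extra olefins must be inert in every later step, so no electrophilic halogen or undirected oxidant is used before the key step.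

12 ⇒ 9 + 10; 9 ⇒ 7 ⇒ 5 ⇒ 4 ⇒ 1 + 2. The N-acyl bond is cut, the acid is traced to a terminal olefin, and then C10–C11 and C12–Br are cut. Anti-carbomagnesiation of 1 by 2 followed by bromination of the C–Mg bond gives the trisubstituted bromo-olefin with bromine cis to C17. The demand is regio- and stereocontrol by the magnesium alkoxide chelate.

17 ⇒ 16 ⇒ 13 + 14. The C–Br bond and then C2–C3 are cut; the side chain comes from prenylation of doubly metalated 13. The demand is alkylation at the primary carbon of 14.

## Other disconnections considered

Alternative 1: The cut is C10–C11 in ring B. Forward, Rh2(OAc)4 (divalent rhodium) would decompose the diazo keto ester A2 and the C10 carbenoid would insert into the tertiary C11–H bond to give the hydrindanone A1.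
- In its favour: 1,5-insertion into a tertiary C–H bond proceeds with retention, so the quaternary C11 and the trans fusion would be inherited from a cyclohexane stereotriad. C11–H is the only C–H bond in a 1,5-relationship to the carbenoid (the other 1,5-carbon, C15, is fully substituted), so site selectivity is inherent.
- Against it here: A1 carries a C9 ketone and a C10 ester that must be excised, and C17 is masked as a silylmethyl group that needs Fleming–Tamao oxidation. Its C12 oxygen is α, so the β bromide would require substitution with inversion at a secondary carbon next to quaternary C11, which is the weakest point. The carbenoid could also attack the activated C–H bonds beside the silyloxy groups. Ring A is not addressed.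
- Comparison: on the ring fusion the stereospecific insertion is the equal or the better of the cycloaddition used in step 15, which depends on endo selectivity. On the C12 bromide (carried in from an sp2 carbon in the chosen plan) and on step economy the chosen plan is better.

Alternative 2: The cut is C11–C16 plus C12–C13. Forward, the triene ester A4 would cyclise on heating or with Me2AlCl to the hydrindene ester A3.
- In its favour: one step forms rings B and C and sets C11, C12 and C16 from C8, with the bromine arriving on an sp2 carbon of defined geometry. This is the reaction type the chosen plan uses as a supporting step (step 15).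
- Against it as the strategic centre: A3 holds C7 as a silyl ether, so ring A would have to be attached afterwards by C–C bond formation at C7 beside the C12 bromide, and C1/C4 would have to be made separately. The ester also needs a further reduction.
- Comparison: for building the bicycle the alternative is the equal of the chosen plan; the chosen plan uses an aldehyde dienophile and saves one oxidation-level change. One point is better in the alternative: with C7 free, a C7 nucleophile could add equatorially to the preformed ketone A5, which would fix C1 by a steric rule instead of by an enzyme. The cost is several more steps and a carbanion generated next to a secondary bromide.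

Alternative 3: The cut is C14–C15. Forward, SmI2 (divalent samarium) in THF/MeOH would reduce the keto enone A7, and the C15 ketyl and the enone β-carbon C14 would couple in a 6-endo closure to A6.
- In its favour: ring C and the C15 carbinol would form in one step, and chelation of samarium between the ketyl oxygen and the C11 ester could place the oxygen axial on the β face. No triene is needed.
- Against it here: A6 has a ketone at C12, so the equatorial bromide again demands reduction and substitution with inversion at a neopentyl carbon. The closure must build a trans-fused six-membered ring on a cyclopentane. The vinyl ketone invites simple reduction or oligomerisation, and A7 already needs the quaternary C11 with three different carbonyl groups.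
- Comparison: for C15 the alternative is better than the chosen plan (one chelation-controlled step instead of epoxidation plus hydride opening). For C12 and for overall step count the chosen plan is better.

Key step: step 19

Convention: locants C1–C17 are those of the target (ring A C1–C6, linker C7, ring B C8–C11 and C16, ring C C11–C16, angular CH2O carbon C17); β is the hydrindane face that carries C17.

Assumption: the vanadium bromoperoxidase is taken to accept 30 in buffered aqueous ethanol, and the C1 cation is taken to live long enough to be captured axially.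

## Route

Step 1
Reactants: 1 prop-2-yn-1-ol; 2 but-3-enylmagnesium bromide
Product: 4 (Z)-2-(bromomethylene)hex-5-en-1-ol, via alkenylmagnesium chelate 3 (not isolated)
Conditions: 2 (2.5 equiv), CuI (10 mol%), Et2O/THF, −10 °C → rt; then BrCCl2CCl2Br, −78 → 0 °C; aq NH4Cl
Reagents that add atoms: 1,2-dibromo-1,1,2,2-tetrachloroethane, BrC(Cl)(Cl)C(Cl)(Cl)Br
Why: Copper-catalysed anti-carbomagnesiation of a propargylic alcohol; the magnesium alkoxide directs the butenyl group to the internal carbon (C11) and holds magnesium on C12 in a five-membered chelate. Bromination of the C–Mg bond with retention gives the Z olefin with bromine cis to the CH2OH group, the geometry that later becomes the cis C12–Br/C17 relationship.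

Step 2
Reactants: 4 (Z)-2-(bromomethylene)hex-5-en-1-ol
Product: 5 (Z)-{[2-(bromomethylene)hex-5-en-1-yl]oxy}(tert-butyl)dimethylsilane
Conditions: TBSCl, imidazole, DMF, 0 °C → rt
Reagents that add atoms: tert-butyldimethylsilyl chloride, CC(C)(C)[Si](C)(C)Cl
Why: Standard silylation of a primary alcohol; the silyl ether masks the future C17 carbinol through the basic, hydridic and ylide steps that follow.

Step 3
Reactants: 5 (Z)-{[2-(bromomethylene)hex-5-en-1-yl]oxy}(tert-butyl)dimethylsilane
Product: 7 (Z)-5-(bromomethylene)-6-(tert-butyldimethylsilyloxy)hexan-1-ol, via B-alkyl-9-BBN adduct 6 (not isolated)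
Conditions: 9-BBN, THF, 0 °C → rt; then NaOH, H2O2, 0 °C → rt
Reagents that add atoms: hydrogen peroxide, OO
Why: Hydroboration–oxidation; 9-BBN adds anti-Markovnikov to the monosubstituted terminal olefin only, and the hindered, electron-poor bromo-olefin is left alone.

Step 4
Reactants: 7 (Z)-5-(bromomethylene)-6-(tert-butyldimethylsilyloxy)hexan-1-ol
Product: 9 (Z)-5-(bromomethylene)-6-(tert-butyldimethylsilyloxy)hexanoic acid, via aldehyde 8 (not isolated)
Conditions: 2,2,6,6-tetramethylpiperidine-1-oxyl (20 mol%), PhI(OAc)2 (2.2 equiv), MeCN/H2O, rt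
Reagents that add atoms: water, O
Why: Nitroxyl-catalysed oxidation of a primary alcohol through the aldehyde hydrate to the acid; the near-neutral medium tolerates the vinyl bromide and the silyl ether.

Step 5
Reactants: 9 (Z)-5-(bromomethylene)-6-(tert-butyldimethylsilyloxy)hexanoic acid; 10 (R)-4-benzyloxazolidin-2-one
Product: 12 (R)-4-benzyl-3-[(Z)-5-(bromomethylene)-6-(tert-butyldimethylsilyloxy)hexanoyl]oxazolidin-2-one, via mixed pivalic anhydride 11 (not isolated)
Conditions: t-BuCOCl, Et3N, THF, −20 °C; then 10, LiCl, −20 °C → rt
Reagents that add atoms: none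
Why: N-Acylation of the oxazolidinone through the mixed anhydride (LiCl/Et3N activation), the usual entry to an Evans imide.

Step 6
Reactants: 13 2-methylprop-2-en-1-ol; 14 1-bromo-3-methylbut-2-ene
Product: 16 6-methyl-2-methylenehept-5-en-1-ol, via dilithiated methallyl alcohol 15 (not isolated)
Conditions: n-BuLi (2.1 equiv), TMEDA, Et2O/hexane, 0 °C → rt; then 14, THF, −78 °C → rt
Reagents that add atoms: none
Why: Double deprotonation (O–H and allylic C–H) gives an alkoxide-stabilised allyllithium that is alkylated at its CH2 terminus by the primary allylic bromide, forming C2–C3 of the ring A chain.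

Step 7
Reactants: 16 6-methyl-2-methylenehept-5-en-1-ol
Product: 17 2-(bromomethyl)-6-methylhepta-1,5-diene
Conditions: CBr4, PPh3, CH2Cl2, 0 °C
Reagents that add atoms: carbon tetrabromide, BrC(Br)(Br)Br
Why: Appel bromination under neutral conditions, which spares the acid-sensitive trisubstituted olefin; allylic transposition is degenerate for this 2-substituted allyl system.

Step 8
Reactants: 12 (R)-4-benzyl-3-[(Z)-5-(bromomethylene)-6-(tert-butyldimethylsilyloxy)hexanoyl]oxazolidin-2-one; 17 2-(bromomethyl)-6-methylhepta-1,5-diene
Product: 19 (R)-4-benzyl-3-[(2S,5Z)-5-(bromomethylene)-6-(tert-butyldimethylsilyloxy)-2-(6-methyl-2-methylenehept-5-en-1-yl)hexanoyl]oxazolidin-2-one, via sodium enolate 18 (not isolated)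
Conditions: NaN(SiMe3)2, THF, −78 °C; then 17, −78 → −40 °C
Reagents that add atoms: none
Why: Evans asymmetric alkylation; the chelated Z enolate is shielded on one face by the (R)-benzyl group, so the allylic bromide enters from the other face and sets C8 as S. The complete C1–C7 chain of ring A is installed in this step.

Step 9
Reactants: 19 (R)-4-benzyl-3-[(2S,5Z)-5-(bromomethylene)-6-(tert-butyldimethylsilyloxy)-2-(6-methyl-2-methylenehept-5-en-1-yl)hexanoyl]oxazolidin-2-one
Product: 20 (2S,5Z)-5-(bromomethylene)-6-(tert-butyldimethylsilyloxy)-2-(6-methyl-2-methylenehept-5-en-1-yl)hexan-1-ol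
Conditions: LiBH4, MeOH (1 equiv), Et2O, 0 °C
Reagents that add atoms: none
Why: Reductive removal of the auxiliary; hydride attacks the exocyclic imide carbonyl without enolisation, so C8 is not epimerised, and the auxiliary is recovered.

Step 10
Reactants: 20 (2S,5Z)-5-(bromomethylene)-6-(tert-butyldimethylsilyloxy)-2-(6-methyl-2-methylenehept-5-en-1-yl)hexan-1-ol
Product: 21 (2S,5Z)-5-(bromomethylene)-6-(tert-butyldimethylsilyloxy)-2-(6-methyl-2-methylenehept-5-en-1-yl)hexanal
Conditions: Dess–Martin periodinane, NaHCO3, CH2Cl2, 0 °C → rt
Reagents that add atoms: none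
Why: Buffered Dess–Martin oxidation; the α-branched aldehyde is used at once so that C8 has no opportunity to epimerise.

Step 11
Reactants: 21 (2S,5Z)-5-(bromomethylene)-6-(tert-butyldimethylsilyloxy)-2-(6-methyl-2-methylenehept-5-en-1-yl)hexanal; 22 2-(triphenylphosphoranylidene)propanal
Product: 23 (2E,4S,7Z)-7-(bromomethylene)-8-(tert-butyldimethylsilyloxy)-2-methyl-4-(6-methyl-2-methylenehept-5-en-1-yl)oct-2-enal
Conditions: 22 (1.5 equiv), toluene, 80 °C
Reagents that add atoms: none
Why: Wittig olefination with a stabilised formyl ylide, which gives the E trisubstituted enal (C15=C16 with its methyl); the weakly basic ylide does not enolise the aldehyde.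

Step 12
Reactants: 23 (2E,4S,7Z)-7-(bromomethylene)-8-(tert-butyldimethylsilyloxy)-2-methyl-4-(6-methyl-2-methylenehept-5-en-1-yl)oct-2-enal
Product: 24 tert-butyl{[(2Z,5S,6E)-2-(bromomethylene)-7-methyl-5-(6-methyl-2-methylenehept-5-en-1-yl)nona-6,8-dien-1-yl]oxy}dimethylsilane
Conditions: Ph3PCH3Br, KOtBu, THF, 0 °C; then 23, −78 → 0 °C
Reagents that add atoms: methyltriphenylphosphonium bromide, C[P+](c1ccccc1)(c1ccccc1)c1ccccc1.[Br-]
Why: Wittig methylenation of the enal completes the diene (C13=C14); 1,2-addition of the non-stabilised ylide is faster than γ-deprotonation, so C8 is untouched.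

Step 13
Reactants: 24 tert-butyl{[(2Z,5S,6E)-2-(bromomethylene)-7-methyl-5-(6-methyl-2-methylenehept-5-en-1-yl)nona-6,8-dien-1-yl]oxy}dimethylsilane
Product: 25 (2Z,5S,6E)-2-(bromomethylene)-7-methyl-5-(6-methyl-2-methylenehept-5-en-1-yl)nona-6,8-dien-1-ol
Conditions: Bu4NF, THF, 0 °C
Reagents that add atoms: none
Why: Fluoride desilylation; no other group in 24 is sensitive to fluoride.

Step 14
Reactants: 25 (2Z,5S,6E)-2-(bromomethylene)-7-methyl-5-(6-methyl-2-methylenehept-5-en-1-yl)nona-6,8-dien-1-ol
Product: 26 (2Z,5S,6E)-2-(bromomethylene)-7-methyl-5-(6-methyl-2-methylenehept-5-en-1-yl)nona-6,8-dienal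
Conditions: Dess–Martin periodinane, NaHCO3, CH2Cl2, 0 °C; used directly
Reagents that add atoms: none
Why: Oxidation of the allylic alcohol to the Z β-bromo enal under buffered, non-nucleophilic conditions that should preserve the olefin geometry; the activated triene is taken on without storage.

Step 15
Reactants: 26 (2Z,5S,6E)-2-(bromomethylene)-7-methyl-5-(6-methyl-2-methylenehept-5-en-1-yl)nona-6,8-dienal
Product: 27 12β-bromo-15-methyl-8α-(6-methyl-2-methylenehept-5-en-1-yl)-trans-hydrind-14-ene-11β-carbaldehyde (C16–H α)
Conditions: Me2AlCl (1.1 equiv), CH2Cl2, −78 → −30 °C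
Reagents that add atoms: none
Why: Intramolecular Diels–Alder reaction of a 1,6,8-nonatriene with a Lewis-acid-activated α-substituted enal. Allylic 1,3-strain between the C15 methyl and the C8 substituents puts C8–H in the diene plane, so the tether reaches one diene face (sets C16 relative to C8); the endo formyl group gives the trans fusion (C11), and the Z dienophile geometry places C12–Br cis to C17. Me2AlCl also scavenges protic acid, which protects the 1,5-diene side chain.

Step 16
Reactants: 27 12β-bromo-15-methyl-8α-(6-methyl-2-methylenehept-5-en-1-yl)-trans-hydrind-14-ene-11β-carbaldehyde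
Product: 28 [12β-bromo-15-methyl-8α-(6-methyl-2-methylenehept-5-en-1-yl)-trans-hydrind-14-en-11β-yl]methanol
Conditions: NaBH4, MeOH, 0 °C
Reagents that add atoms: none
Why: Borohydride reduction of a neopentyl aldehyde; C11 has no hydrogen, so neither epimerisation nor elimination of the β-bromide is possible.

Step 17
Reactants: 28 [12β-bromo-15-methyl-8α-(6-methyl-2-methylenehept-5-en-1-yl)-trans-hydrind-14-en-11β-yl]methanol
Product: 29 14β,15β-epoxide of 28
Conditions: VO(acac)2 (5 mol%), t-BuOOH (decane), CH2Cl2, 0 °C → rt
Reagents that add atoms: tert-butyl hydroperoxide, CC(C)(C)OO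
Why: Hydroxyl-directed epoxidation; the axial C17–OH binds the pentavalent vanadium peroxide and delivers oxygen to the β face of C14=C15 (sets C14 and C15). The side-chain olefins carry no directing hydroxyl and are not epoxidised by this reagent.

Step 18
Reactants: 29 14β,15β-epoxide of 28
Product: 30 12β-bromo-11β-(hydroxymethyl)-15α-methyl-8α-(6-methyl-2-methylenehept-5-en-1-yl)-trans-hydrindan-15β-ol
Conditions: LiAlH4, THF, 0 °C → rt
Reagents that add atoms: none
Why: Hydride opens the trisubstituted epoxide at the secondary carbon C14 in the trans-diaxial sense (Fürst–Plattner rule), leaving the oxygen axial (β) on C15 with the methyl equatorial. The hindered equatorial C12 bromide should resist SN2 reduction at this temperature.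

Step 19
Reactants: 30 12β-bromo-11β-(hydroxymethyl)-15α-methyl-8α-(6-methyl-2-methylenehept-5-en-1-yl)-trans-hydrindan-15β-ol
Product: 31 (1S,4S)-4-bromo-1-{[12β-bromo-15β-hydroxy-11β-(hydroxymethyl)-15α-methyl-trans-hydrindan-8α-yl]methyl}-5,5-dimethylcyclohexan-1-ol (deacetyl target; OH axial, Br equatorial, cis)
Conditions: vanadium-dependent bromoperoxidase (the enzyme is chosen by screening for (1S,4S)-31), KBr, H2O2 (slow addition), Na3VO4 (trace), MES buffer pH 6.5/EtOH, 25 °C
Reagents that add atoms: potassium bromide, [K+].[Br-]; water, O
Why: The enzyme oxidises bromide with H2O2 at its vanadate (pentavalent vanadium) site and passes electrophilic bromine to the only trisubstituted, most electron-rich olefin (C4=C5); the C1=C6 olefin attacks the tertiary end C5 through its methylene carbon C6 and water takes the C1 cation, which is the known bromoperoxidase-mediated bromonium cyclization of terpenoid 1,5-dienes with water as the terminating nucleophile. Ring A closes in the 6-endo-trig mode through a chair-like array in which C4–Br becomes equatorial. C4 is set by the olefin face that the enzyme pocket presents to bromine, because the substrate has no bias of its own across the C7 hinge. C1 is set at the cation stage: axial capture by water, anti to the axial C–H bonds at C2 and C6, lets the bulky C7 substituent settle equatorial and gives the required cis C4–Br/C1–O pair, whereas capture antiperiplanar to the new C5–C6 bond would force C7 axial against the axial C5 methyl. The step needs one olefin to act as the electrophile partner and the other as the nucleophile, which the substitution pattern provides, and it needs the C1 cation to meet water before it loses a proton. The substrate offers no internal competitor: C15–OH is on the β face opposite to the α-oriented C7 chain and cannot reach C1, C17–OH is too remote, and the existing bromide and hydroxyls are inert to bromide/H2O2.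

Step 20
Reactants: 31 (1S,4S)-4-bromo-1-{[12β-bromo-15β-hydroxy-11β-(hydroxymethyl)-15α-methyl-trans-hydrindan-8α-yl]methyl}-5,5-dimethylcyclohexan-1-ol
Product: 33 C1,C17-diacetate of 31, via C17 monoacetate 32 (not isolated)
Conditions: Ac2O, 4-(dimethylamino)pyridine, Et3N, CH2Cl2, rt → 40 °C
Reagents that add atoms: acetic anhydride, CC(=O)OC(C)=O
Why: Nucleophile-catalysed acylation; the primary C17–OH reacts first, then the tertiary C1–OH. The C15–OH, flanked by the ring-fusion methine and syn-axial to C17, should stay free.

Step 21
Reactants: 33 C1,C17-diacetate of 31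
Product: 34 (1S,4S)-4-bromo-1-{[(8S,11S,12S,15R,16S)-12-bromo-15-hydroxy-11-(hydroxymethyl)-15-methyl-trans-hydrindan-8-yl]methyl}-5,5-dimethylcyclohexyl acetate (target)
Conditions: K2CO3 (cat.), MeOH, 0 °C
Reagents that add atoms: none
Why: Base-catalysed transesterification cleaves the primary acetate much faster than the hindered tertiary C1 acetate. Both bromides are equatorial and have no antiperiplanar hydrogen, so E2 elimination is not expected.

## Compound list

1 | prop-2-yn-1-ol | C#CCO | starting material
2 | but-3-enylmagnesium bromide | C=CCC[Mg]Br | starting material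
3 | alkenylmagnesium chelate, 4-(but-3-enyl)-2,5-dihydro-1,2-oxamagnesole | C=CCCC1=C[Mg]OC1 | intermediate (not isolated)
4 | (Z)-2-(bromomethylene)hex-5-en-1-ol | Br/C=C(\CO)CCC=C | intermediate
5 | (Z)-{[2-(bromomethylene)hex-5-en-1-yl]oxy}(tert-butyl)dimethylsilane | Br/C=C(\CO[Si](C)(C)C(C)(C)C)CCC=C | intermediate
6 | 9-[(Z)-5-(bromomethylene)-6-(tert-butyldimethylsilyloxy)hexyl]-9-borabicyclo[3.3.1]nonane | Br/C=C(\CO[Si](C)(C)C(C)(C)C)CCCCB1C2CCCC1CCC2 | intermediate (not isolated)
7 | (Z)-5-(bromomethylene)-6-(tert-butyldimethylsilyloxy)hexan-1-ol | Br/C=C(\CO[Si](C)(C)C(C)(C)C)CCCCO | intermediate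
8 | (Z)-5-(bromomethylene)-6-(tert-butyldimethylsilyloxy)hexanal | Br/C=C(\CO[Si](C)(C)C(C)(C)C)CCCC=O | intermediate (not isolated)
9 | (Z)-5-(bromomethylene)-6-(tert-butyldimethylsilyloxy)hexanoic acid | Br/C=C(\CO[Si](C)(C)C(C)(C)C)CCCC(=O)O | intermediate
10 | (R)-4-benzyloxazolidin-2-one | O=C1N[C@H](Cc2ccccc2)CO1 | starting material
11 | mixed pivalic anhydride of 9 | Br/C=C(\CO[Si](C)(C)C(C)(C)C)CCCC(=O)OC(=O)C(C)(C)C | intermediate (not isolated)
12 | (R)-4-benzyl-3-[(Z)-5-(bromomethylene)-6-(tert-butyldimethylsilyloxy)hexanoyl]oxazolidin-2-one | Br/C=C(\CO[Si](C)(C)C(C)(C)C)CCCC(=O)N1[C@H](Cc2ccccc2)COC1=O | intermediate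
13 | 2-methylprop-2-en-1-ol | C=C(C)CO | starting material
14 | 1-bromo-3-methylbut-2-ene | CC(C)=CCBr | starting material
15 | dilithiated methallyl alcohol, lithium 2-(lithiomethyl)prop-2-en-1-olate | [Li]CC(=C)CO[Li] | intermediate (not isolated)
16 | 6-methyl-2-methylenehept-5-en-1-ol | C=C(CO)CCC=C(C)C | intermediate
17 | 2-(bromomethyl)-6-methylhepta-1,5-diene | C=C(CBr)CCC=C(C)C | intermediate
18 | sodium (Z)-enolate of 12 | [Na]O/C(N1[C@H](Cc2ccccc2)COC1=O)=C\CC/C(CO[Si](C)(C)C(C)(C)C)=C/Br | intermediate (not isolated)
19 | (R)-4-benzyl-3-[(2S,5Z)-5-(bromomethylene)-6-(tert-butyldimethylsilyloxy)-2-(6-methyl-2-methylenehept-5-en-1-yl)hexanoyl]oxazolidin-2-one | C=C(CCC=C(C)C)C[C@H](CC/C(CO[Si](C)(C)C(C)(C)C)=C/Br)C(=O)N1[C@H](Cc2ccccc2)COC1=O | intermediate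
20 | (2S,5Z)-5-(bromomethylene)-6-(tert-butyldimethylsilyloxy)-2-(6-methyl-2-methylenehept-5-en-1-yl)hexan-1-ol | C=C(CCC=C(C)C)C[C@H](CC/C(CO[Si](C)(C)C(C)(C)C)=C/Br)CO | intermediate
21 | (2S,5Z)-5-(bromomethylene)-6-(tert-butyldimethylsilyloxy)-2-(6-methyl-2-methylenehept-5-en-1-yl)hexanal | C=C(CCC=C(C)C)C[C@H](CC/C(CO[Si](C)(C)C(C)(C)C)=C/Br)C=O | intermediate
22 | 2-(triphenylphosphoranylidene)propanal | CC(C=O)=P(c1ccccc1)(c1ccccc1)c1ccccc1 | starting material
23 | (2E,4S,7Z)-7-(bromomethylene)-8-(tert-butyldimethylsilyloxy)-2-methyl-4-(6-methyl-2-methylenehept-5-en-1-yl)oct-2-enal | C=C(CCC=C(C)C)C[C@H](CC/C(CO[Si](C)(C)C(C)(C)C)=C/Br)/C=C(\C)C=O | intermediate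
24 | tert-butyl{[(2Z,5S,6E)-2-(bromomethylene)-7-methyl-5-(6-methyl-2-methylenehept-5-en-1-yl)nona-6,8-dien-1-yl]oxy}dimethylsilane | C=C(CCC=C(C)C)C[C@H](CC/C(CO[Si](C)(C)C(C)(C)C)=C/Br)/C=C(\C)C=C | intermediate
25 | (2Z,5S,6E)-2-(bromomethylene)-7-methyl-5-(6-methyl-2-methylenehept-5-en-1-yl)nona-6,8-dien-1-ol | C=C(CCC=C(C)C)C[C@H](CC/C(CO)=C/Br)/C=C(\C)C=C | intermediate
26 | (2Z,5S,6E)-2-(bromomethylene)-7-methyl-5-(6-methyl-2-methylenehept-5-en-1-yl)nona-6,8-dienal | C=C(CCC=C(C)C)C[C@H](CC/C(C=O)=C/Br)/C=C(\C)C=C | intermediate
27 | 12β-bromo-15-methyl-8α-(6-methyl-2-methylenehept-5-en-1-yl)-trans-hydrind-14-ene-11β-carbaldehyde (C16–H α) | C=C(CCC=C(C)C)C[C@@H]2CC[C@]3(C=O)[C@@H](Br)CC=C(C)[C@@H]23 | intermediate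
28 | [12β-bromo-15-methyl-8α-(6-methyl-2-methylenehept-5-en-1-yl)-trans-hydrind-14-en-11β-yl]methanol | C=C(CCC=C(C)C)C[C@@H]2CC[C@]3(CO)[C@@H](Br)CC=C(C)[C@@H]23 | intermediate
29 | 14β,15β-epoxide of 28 | C=C(CCC=C(C)C)C[C@@H]2CC[C@]3(CO)[C@@H](Br)C[C@H]4O[C@@]4(C)[C@@H]23 | intermediate
30 | 12β-bromo-11β-(hydroxymethyl)-15α-methyl-8α-(6-methyl-2-methylenehept-5-en-1-yl)-trans-hydrindan-15β-ol (key-step precursor) | C=C(CCC=C(C)C)C[C@@H]2CC[C@]3(CO)[C@@H](Br)CC[C@@](C)(O)[C@@H]23 | intermediate
31 | (1S,4S)-4-bromo-1-{[12β-bromo-15β-hydroxy-11β-(hydroxymethyl)-15α-methyl-trans-hydrindan-8α-yl]methyl}-5,5-dimethylcyclohexan-1-ol (key-step product) | O[C@]1(C[C@@H]2CC[C@]3(CO)[C@@H](Br)CC[C@@](C)(O)[C@@H]23)CC[C@H](Br)C(C)(C)C1 | intermediate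
32 | C17 monoacetate of 31 | O[C@]1(C[C@@H]2CC[C@]3(COC(C)=O)[C@@H](Br)CC[C@@](C)(O)[C@@H]23)CC[C@H](Br)C(C)(C)C1 | intermediate (not isolated)
33 | C1,C17-diacetate of 31 | CC(=O)O[C@]1(C[C@@H]2CC[C@]3(COC(C)=O)[C@@H](Br)CC[C@@](C)(O)[C@@H]23)CC[C@H](Br)C(C)(C)C1 | intermediate
34 | (1S,4S)-4-bromo-1-{[(8S,11S,12S,15R,16S)-12-bromo-15-hydroxy-11-(hydroxymethyl)-15-methyl-trans-hydrindan-8-yl]methyl}-5,5-dimethylcyclohexyl acetate | CC(=O)O[C@]1(C[C@@H]2CC[C@]3(CO)[C@@H](Br)CC[C@@](C)(O)[C@@H]23)CC[C@H](Br)C(C)(C)C1 | target

## Step count and least certain steps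

Total step count: 21. Longest linear sequence: 19 steps (steps 1–5 and 8–21, from 1 and 2); steps 6 and 7 form the side branch that delivers 17.

Step 19 (key step). The most likely failures are:
- water capture at C1 from the equatorial direction, the antiperiplanar mode usual in cation–olefin cyclizations, which would invert C1;
- proton loss from the C1 cation instead of hydration;
- poor discrimination between the two faces of C4=C5;
- plain bromohydrin formation at C4=C5 without ring closure.

The reasons are that the substrate has no bias across C7, the axial trajectory at C1 passes the axial C5 methyl, and the substrate is much larger than the terpenes normally offered to such enzymes.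

Fallback, setting out from 30: Et2SBr·SbCl5Br (bromodiethylsulfonium bromopentachloroantimonate) in MeNO2 at −25 °C, a stoichiometric bromonium donor known for polyene cyclization, should close ring A with proton loss. This would give the ring A C1=C2 olefin F1 and the ring A C1=C6 olefin F2, each accompanied by the series of opposite ring A configuration; these are diastereomers because the bicycle is enantiopure, and would be separated by chromatography. Oxymercuration of F1 and F2 with Hg(OAc)2 (divalent mercury) in THF/H2O adds water in the Markovnikov, trans-diaxial sense through the organomercurial F3 and the organomercurial F4, and NaBH4/NaOH demercuration would leave the hydroxyl axial on C1. This stereochemical rule differs from that of direct cation capture. The sequence comes back to the route at 31.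

Step 15. The likely failures are loss of the Z geometry of the β-bromo enal before cycloaddition (halide addition–elimination on the Lewis-acid complex), which would scramble C12; competition of the exo-formyl transition state, which would give the cis ring fusion; and Lewis-acid-triggered reaction of the side-chain olefins with the activated aldehyde.

Fallback, setting out from 26: NaClO2/NaH2PO4/2-methyl-2-butene would give the trienoic acid F5, and Me3SiCHN2 the methyl ester F6, a configurationally more robust bromoacrylate. Its thermal intramolecular Diels–Alder reaction (toluene, 110 °C, radical inhibitor, no Lewis acid) would give the hydrindene methyl ester F7. Reduction with i-Bu2AlH at −78 °C comes back to the route at 28.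

Step 17. The likely failure is slow oxygen delivery from a bishomoallylic hydroxyl, so that unselective oxidation of the side-chain olefins or acid-promoted opening of the epoxide (transannular ether formation from C17–OH through a C15 cation) competes.

Fallback, setting out from 27: NaClO2/NaH2PO4/2-methyl-2-butene would give the hydrindene carboxylic acid F8. Iodolactonization (I2, NaHCO3, MeCN, 0 °C, dark) would give the bridged iodolactone F9. The C17 carboxylate can reach C15 only from the β face, iodine ends axial on C14, and iodonium formation at the side-chain olefins is reversible and unproductive. LiAlH4 in THF reduces the lactone; the freed C15 alkoxide closes onto C14 to give 29, which hydride opens at C14 (or hydride reduces the C–I bond directly). Both paths come back to the route at 30.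

Step 20. The likely failure is sluggish acylation of the axial C1–OH (syn-axial C5 methyl), which calls for forcing conditions under which the C15–OH begins to react; acidic acylation catalysts would risk ionisation of a tertiary carbinol.

Fallback, setting out from 31: t-Bu2Si(OTf)2/2,6-lutidine should tie the 1,3-diaxial pair C15–OH/C17–OH into the cyclic silylene F10. Ac2O with 4-(dimethylamino)pyridine at 40–60 °C can then be forced onto the only free hydroxyl to give the silylene acetate F11. HF·pyridine removes the silylene and comes back to the route at 34.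

## Further compounds

F1 | step 19 | ring A C1=C2 olefin (proton-loss cyclization product, C4 S) | C1(C[C@@H]2CC[C@]3(CO)[C@@H](Br)CC[C@@](C)(O)[C@@H]23)=CC[C@H](Br)C(C)(C)C1
F2 | step 19 | ring A C1=C6 olefin (proton-loss cyclization product, C4 S) | C1(C[C@@H]2CC[C@]3(CO)[C@@H](Br)CC[C@@](C)(O)[C@@H]23)=CC(C)(C)[C@@H](Br)CC1
F3 | step 19 | C2 acetoxymercurio carbinol from F1 (OH on C1 and Hg on C2 trans-diaxial) | O[C@]1(C[C@@H]2CC[C@]3(CO)[C@@H](Br)CC[C@@](C)(O)[C@@H]23)[C@@H]([Hg]OC(C)=O)C[C@H](Br)C(C)(C)C1
F4 | step 19 | C6 acetoxymercurio carbinol from F2 (OH on C1 and Hg on C6 trans-diaxial) | O[C@]1(C[C@@H]2CC[C@]3(CO)[C@@H](Br)CC[C@@](C)(O)[C@@H]23)CC[C@H](Br)C(C)(C)[C@H]1[Hg]OC(C)=O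
F5 | step 15 | (2Z,5S,6E)-2-(bromomethylene)-7-methyl-5-(6-methyl-2-methylenehept-5-en-1-yl)nona-6,8-dienoic acid | C=C(CCC=C(C)C)C[C@H](CC/C(C(=O)O)=C/Br)/C=C(\C)C=C
F6 | step 15 | methyl (2Z,5S,6E)-2-(bromomethylene)-7-methyl-5-(6-methyl-2-methylenehept-5-en-1-yl)nona-6,8-dienoate | C=C(CCC=C(C)C)C[C@H](CC/C(C(=O)OC)=C/Br)/C=C(\C)C=C
F7 | step 15 | methyl 12β-bromo-15-methyl-8α-(6-methyl-2-methylenehept-5-en-1-yl)-trans-hydrind-14-ene-11β-carboxylate | C=C(CCC=C(C)C)C[C@@H]2CC[C@]3(C(=O)OC)[C@@H](Br)CC=C(C)[C@@H]23
F8 | step 17 | 12β-bromo-15-methyl-8α-(6-methyl-2-methylenehept-5-en-1-yl)-trans-hydrind-14-ene-11β-carboxylic acid | C=C(CCC=C(C)C)C[C@@H]2CC[C@]3(C(=O)O)[C@@H](Br)CC=C(C)[C@@H]23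
F9 | step 17 | 14α-iodo C17,C15β-lactone of F8 (bridged γ-lactone) | C=C(CCC=C(C)C)C[C@@H]2CC[C@]3(C(=O)O4)[C@@H](Br)C[C@H](I)[C@]4(C)[C@@H]23
F10 | step 20 | C15,C17-O-(di-tert-butylsilylene) derivative of 31 | O[C@]1(C[C@@H]2CC[C@]3(CO[Si](C(C)(C)C)(C(C)(C)C)O4)[C@@H](Br)CC[C@]4(C)[C@@H]23)CC[C@H](Br)C(C)(C)C1
F11 | step 20 | C1 acetate of F10 | CC(=O)O[C@]1(C[C@@H]2CC[C@]3(CO[Si](C(C)(C)C)(C(C)(C)C)O4)[C@@H](Br)CC[C@]4(C)[C@@H]23)CC[C@H](Br)C(C)(C)C1
A1 | alternative 1 | trans-hydrindan-9-one 10-carboxylate (C–H insertion product) | CC(C)(C)[Si](C)(C)OC[C@@H]2C(=O)[C@H](C(=O)OC)[C@]3(C[Si](C)(C)c4ccccc4)[C@H](O[Si](C)(C)C(C)(C)C)CC[C@@](C)(O[Si](CC)(CC)CC)[C@@H]23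
A2 | alternative 1 | α-diazo-β-keto ester on the ring C cyclohexane (insertion precursor) | COC(=O)C(=[N+]=[N-])C(=O)[C@@H](CO[Si](C)(C)C(C)(C)C)[C@H]1[C@@H](C[Si](C)(C)c2ccccc2)[C@H](O[Si](C)(C)C(C)(C)C)CC[C@@]1(C)O[Si](CC)(CC)CC
A3 | alternative 2 | bromo trans-hydrindene methyl ester with C7 silyl ether | CC(C)(C)[Si](C)(C)OC[C@@H]2CC[C@]3(C(=O)OC)[C@@H](Br)CC=C(C)[C@@H]23
A4 | alternative 2 | (Z)-bromoacrylate nonatriene ester (cycloaddition precursor) | CC(C)(C)[Si](C)(C)OC[C@H](CC/C(C(=O)OC)=C/Br)/C=C(\C)C=C
A5 | alternative 2 | (S)-4-bromo-3,3-dimethylcyclohexan-1-one | O=C1CC[C@H](Br)C(C)(C)C1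
A6 | alternative 3 | trans-hydrindane with C15 carbinol and C12 ketone | CC(C)(C)[Si](C)(C)OC[C@@H]2CC[C@]3(C(=O)OC)C(=O)CC[C@@](C)(O)[C@@H]23
A7 | alternative 3 | cyclopentane keto enone (C16 acetyl, C11 acryloyl and ester) | CC(C)(C)[Si](C)(C)OC[C@@H]1CC[C@](C(=O)OC)(C(=O)C=C)[C@H]1C(C)=O
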